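The numbers in the tables were computed from invented constants, and the scatter is random.

The examiner puts the flask on the table: the eta run, carried on to 30 h.

in all of them: substrate 0.050 M; free catalyst 50 µM
- eta: coupling partner 0.075 M; scavenger 0.050 M; the very flask that is asked about, followed so far
- theta: coupling partner 0.037 M; scavenger 0.050 M; run made earlier
- flask: coupling partner 0.0750 M; scavenger 0.0500 M; time 30 h

- eta (time / h: substrate / %, product / %): 0.167: 94.2, 5.8; 0.500: 89.6, 11.5; 0.833: 83.8, 16.2; 1.33: 81.6, 19.4; 2.00: 77.8, 21.4; 2.50: 77.4, 22.2
- theta (time / h: substrate / %, product / %): 0.833: 88.9, 10.8; 2.50: 81.4, 18.5; 4.00: 77.2, 21.0; 6.00: 78.2, 21.7; 10.0: 77.5, 22.7; 12.0: 79.3, 23.3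

(scatter of a reading: 1 percentage point)

- part of the substrate that has reacted at 30 h
- share of the unused coupling partner that is free and not bound as idle adduct, at 30 h

Examiner: Will the eta flask keep going?
Candidate: I doubt it. Theta's last product readings average 22.6% of the substrate, give or take 0.58 percentage points, and eta's last reading is 22.2%.

Examiner: Is coupling partner short?
Candidate: No. Theta had about half of eta's charge, and if one coupling partner goes per product, its late readings used 30.5% of that charge. Yet theta's late readings lie level with eta's last reading, within the scatter.

Examiner: So where is the loss?
Candidate: My assumption is that free catalyst dies while waiting for substrate. Then each turnover grows riskier as substrate falls. I therefore carry the reach, the natural log of substrate charged over substrate left at the stop. It should scale with the free catalyst charge. From theta it is 0.256.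

Examiner: Where is that weak?
Candidate: Eta and theta share one free catalyst charge, so the scaling is untested. Replacing falling substrate by its mean fraction, 0.887, gives 0.255, so the mean costs little here. For the eta flask at 30 h, I expect 22.6% reacted. On free coupling partner the runs are silent, so I give no number.

The forecast said 23% (21.5% to 25.5%) and 70% free (30% to 97%), on the suggestion that “the catalyst dies per turnover”.

The flask gives 22.7% reacted and 100% free, the latter above the forecast's range, with idle adduct at 0 M.

    substrate + free catalyst → catalyst intermediate A (k = 17.0 M⁻¹ s⁻¹)
    catalyst intermediate A ⇌ catalyst intermediate B (K = 0.180, k = 0.800 s⁻¹)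
    coupling partner + catalyst intermediate B → catalyst intermediate C (k = 13.0 M⁻¹ s⁻¹)
    catalyst intermediate C ⇌ released group + catalyst intermediate D (K = 0.0190 M, k = 1.00 s⁻¹)
    catalyst intermediate D → free catalyst + product (k = 0.430 s⁻¹)
    coupling partner + released group ⇌ idle adduct, settled at all times (K = 10.0 M⁻¹)
    scavenger + released group → scavenged by-product (k = 0.500 M⁻¹ s⁻¹)
    free catalyst → spent catalyst (k = 0.00330 s⁻¹)

In the asked flask, just after the start, substrate used free catalyst 260 times as fast as the loss to spent catalyst. Multiplied by the ratio of free catalyst charge to substrate charge, that start ratio gives a reach of 0.257. A neighbour flask was charged with 2.0 × 10⁻⁴ M of free catalyst, 4.00 times the asked charge. Its reach from the reading is 1.02, which gives 63.9% reacted. That neighbour gave 64.3%, with 36% of its substrate left.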